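## Structural features

The target, (5R)-7-(3,4-dihydroxyphenyl)-5-hydroxy-1-(4-hydroxy-3-methoxyphenyl)heptan-3-one, is an open-chain diarylheptanoid. A guaiacyl ring on C1 and a catechol ring on C7 are joined by an unbranched seven-carbon chain, and the chain holds no further ring. The chain carries a ketone at C3 and a secondary alcohol at C5, an aldol-type β-hydroxy ketone. C5 is the only stereocentre, so no stereocentres stand next to each other and there is no relative configuration to control. The fragile parts are the β-hydroxy ketone, which can lose water to the conjugated enone or cleave by retro-aldol under base, strong acid or heat, and the catechol, which is oxidised by air once deprotonated. The real difficulty is that C5 is flanked by two methylene arms, C4 and C6, that differ only two atoms further out, and that two very similar arylethyl ends must be placed at the correct termini. The key step uses the fact that C3–C4–C5(O)–C6–C7 is the carbon skeleton of 3-hydroxyglutaric acid. In the cyclic anhydride, C5 lies on a mirror plane and the two carbonyl carbons (the future C3 and C7) are enantiotopic, so choosing one of them for C–C bond formation creates the C5 stereocentre without a bond being made at C5 and leaves the two ends at different oxidation levels.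

## Logic of the disconnections

13 ⇒ 12. The O–Si bond at C5 is cut last. The C5 oxygen stays masked through every step in which a carbonyl group sits β to it on either side, which removes the dehydration and retro-aldol pathways until the end. The forward step must be a non-basic desilylation that the catechol and the free aldol tolerate.

12 ⇒ 11. The three aryl O–CH2Ph bonds and the two C7–H bonds are cut, which puts a carbonyl at C7 and benzyl groups on all three phenols. A C7 carbonyl is what an acyl coupling leaves behind, and one hydrogenation can remove it together with all benzyl groups. The forward step must hydrogenolyse an aryl ketone flanked by an electron-rich ring while leaving the dialkyl ketone at C3 and the silyl ether alone.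

11 ⇒ 7 + 10. The C7–aryl bond is cut at the acyl oxidation level. This splits off the whole catechol ring as 10, made in the flask from 8 through 9. The forward step must be a neutral acyl cross-coupling, so that no enolate forms next to the silyloxy group and the C3 ketone is not attacked.

7 ⇒ 6. The C7–S bond is cut. This only activates the carboxyl group of 6 for the coupling; the activation must not eliminate the β-silyloxy group.

6 ⇒ 5 + 4. The C2–C3 bond is cut, which is the strategic disconnection. It reveals the hidden symmetry of the C3–C7 segment: 5 is achiral, is bought, and already holds five of the seven chain carbons and the C5 oxygen. The forward step must select one of two enantiotopic carbonyl groups, couple an sp3 zinc reagent that has β-hydrogens, stop after one addition and leave the silyloxy group in place. The precursor design is tightened in three ways. Rhodium with a P,N ligand is chosen over palladium because the nucleophile is a β-hydrogen-bearing alkylzinc halide. The zinc reagent is generated by LiCl-promoted insertion so that it is a soluble, titrated THF solution that can be added slowly. Benzyl is used on every phenol so that one later hydrogenation unmasks all three.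

4 ⇒ 3. The C–Zn bond is cut back to the C–I bond; direct zinc insertion tolerates the benzyl ether and the methoxy group.

3 ⇒ 2. The C–I bond is cut back to the primary alcohol; the forward step is a neutral iodination that does not eliminate to the styrene.

2 ⇒ 1. The phenolic O–benzyl bond is cut; the forward step must alkylate the phenol and not the aliphatic alcohol, which the acidity difference secures.

## Other disconnections considered

Alternative 1: The cut is the C5–H bond. 13 is traced through the (R)-hydroxy enone A2 back to the hept-1-ene-3,5-dione A1, in which both aryl arms and all seven chain carbons are already in place. In the forward direction a nicotinamide-dependent ketoreductase with cofactor recycling would deliver hydride to C5 only, on the face that gives A2. One catalytic hydrogenation would then saturate C1=C2 and remove the two benzyl groups.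
- In its favour: after the key step every chain carbon and both oxygen functions are at their final position and oxidation level. A1 should be reachable by short curcuminoid-type condensation chemistry. The styryl conjugation lowers the reactivity of the C3 carbonyl, which is the right bias for site selection.
- Against it: A1 is a β-diketone that should exist largely as a chelated, conjugated enol, a poor form for hydride transfer. It is large, lipophilic and sparingly soluble in water. An enzyme combining C5 site selectivity, (R) facial selectivity and no over-reduction to the diol would have to be found by panel screening and cannot be predicted.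
- Comparison: on structure this plan is better than the chosen one, because no oxidation-level change is needed after the stereo-defining step, whereas the chosen route must still turn the C7 carboxyl into a methylene group. On step economy it is also better (about five steps against eight). On mechanism the two are equal: each rests on a catalyst telling apart two carbonyl groups of one substrate, and each is an extrapolation. The chosen plan has two advantages: the stereocentre is carried as a silyl ether instead of a free aldol, and a precedented detour from the same anhydride exists if the selection fails.

Alternative 2: The cut is the C3–C4 bond, with C3 as an acyl-anion equivalent. The 2-lithio-1,3-dithiane A5, made by deprotonation of the dithiane A4, would open the chiral-pool-derived (R)-epoxide A3 at its terminal CH2 in an SN2 reaction to give the dithiane carbinol A6. Unmasking of the dithiane and debenzylation would then lead to 13.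
- In its favour: the C5 configuration is bought and not made, so it does not depend on any catalyst. On stereochemical security and on precedent this plan is better than the chosen one, since every step is an established reaction type. It is also convergent, and its longest linear sequence (about six steps) would be shorter than that of the chosen route.
- Against it: opening an epoxide with a 2-alkyl dithiane anion needs a strong base and a polar additive, in the presence of three benzyl ethers with acidic benzylic protons. The dithiane must be removed with electrophilic or oxidative reagents in the presence of three electron-rich rings, and removed completely before hydrogenolysis because sulfur poisons palladium. A3 and A4 each need about three steps, so the total is about nine.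
- Comparison: on total step count it is comparable or slightly worse. On reagent profile (stoichiometric organolithium, sulfur waste, an extra unmasking step) it is worse. On the main uncertainty of the chosen plan, catalyst-controlled selection, it is better.

Alternative 3: The cut is the C5–C6 bond. Under silyl Lewis acid activation, a chiral copper(I) catalyst would add the Grignard reagent A8 to the unsubstituted ring carbon next to oxygen of the 2-aryl-4-pyrone A7, giving the dihydropyranone A9 after hydrolysis of the silyl enol ether. The aryl-bearing ring carbon of A9 maps onto C1 of 13 and the ring oxygen onto the C5 hydroxyl oxygen. Saturation of the ring double bond, hydrogenolytic opening of the benzylic ring C–O bond and debenzylation would then complete 13, possibly in one operation.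
- In its favour: the C–C bond and the stereocentre are formed in the same event, and the C3 carbonyl and the C5 oxygen are built in. On step economy it is equal to or better than the chosen plan (about two to three steps to each partner, then two).
- Against it: a 4-pyrone is aromatic and a weak acceptor, and the electron-rich 2-aryl group weakens it further. Asymmetric dearomative alkylation is established for related benzo-fused and nitrogen analogues, so a monocyclic 2-aryl-4-pyrone is an extrapolation. In A9 the stereocentre carries an oxygen β to the ketone, so reversible ring opening by retro-oxa-Michael reaction could erode the configuration. The final opening of a cyclic benzylic ether may stop at the saturated ring ether.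
- Comparison: on mechanism the two plans are equal in risk, because both key steps go beyond direct precedent and both end with a benzylic hydrogenolysis. The chosen plan protects its stereocentre better and has a precedented detour from the same starting material, while Alternative 3 would be shorter if its key step worked.

Key step: step 4

Assumption: the sense of induction of the rhodium–ligand pair on 5 cannot be predicted, so the ligand antipode that leads to (S)-6 is fixed in the first run by correlation with 6 of secured configuration.

Remark on descriptors: C5 of 13 and 12 is R. Compounds 6, 7 and 11 have the same arrangement in space but are S, because the arm towards C7 outranks the arm towards C3 as long as C7 is a carboxyl, thioester or aryl-ketone carbon.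

## Route

Step 1
Reactants: 1 homovanillyl alcohol [4-(2-hydroxyethyl)-2-methoxyphenol]
Product: 2 2-[4-(benzyloxy)-3-methoxyphenyl]ethan-1-ol
Conditions: BnBr, K2CO3, acetone, reflux
Reagents that add atoms: benzyl bromide, BrCc1ccccc1
Why: Williamson ether synthesis; carbonate deprotonates only the phenol, so the phenoxide is benzylated and the primary alcohol stays free.

Step 2
Reactants: 2 2-[4-(benzyloxy)-3-methoxyphenyl]ethan-1-ol
Product: 3 1-(benzyloxy)-4-(2-iodoethyl)-2-methoxybenzene
Conditions: PPh3, I2, imidazole, CH2Cl2, 0 °C to rt
Reagents that add atoms: iodine, II
Why: Appel-type iodination of a primary alcohol through the alkoxyphosphonium salt and SN2 displacement by iodide; the conditions are neutral, so the benzyl ether survives and elimination to the styrene is not expected.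

Step 3
Reactants: 3 1-(benzyloxy)-4-(2-iodoethyl)-2-methoxybenzene
Product: 4 {2-[4-(benzyloxy)-3-methoxyphenyl]ethyl}zinc iodide, obtained as a titrated THF solution and used as such
Conditions: Zn dust (activated with BrCH2CH2Br and TMSCl), LiCl, THF, 25–40 °C
Reagents that add atoms: zinc, [Zn]
Why: LiCl-promoted direct insertion of zinc into a primary C–I bond; aryl ethers are inert to the reagent and a 2-arylethylzinc halide is stable in THF at this temperature.

Step 4
Reactants: 5 3-[(tert-butyldimethylsilyl)oxy]glutaric anhydride [4-[(tert-butyldimethylsilyl)oxy]oxane-2,6-dione]; 4 {2-[4-(benzyloxy)-3-methoxyphenyl]ethyl}zinc iodide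
Product: 6 (3S)-7-[4-(benzyloxy)-3-methoxyphenyl]-3-[(tert-butyldimethylsilyl)oxy]-5-oxoheptanoic acid
Conditions: [Rh(cod)Cl]2 (cat.), t-Bu-PHOX (cat., antipode as in the assumption), THF, 50 °C, slow addition of 4; then cold 1 M HCl
Reagents that add atoms: none
Why: Proposed new method: a rhodium(I) centre carrying the chiral P,N ligand should insert into one of the two enantiotopic acyl–oxygen bonds of 5 to give an acyl-rhodium(III) carboxylate, take up the arylethyl group of 4 by transmetalation and form the C2–C3 bond by acyl–alkyl reductive elimination, the product leaving as the zinc carboxylate of 6 (insertion and transmetalation may occur in the reverse order on rhodium without changing the outcome). The closest known reaction type is the rhodium- or palladium-catalysed enantioselective alkylation of meso succinic and 3,5-disubstituted glutaric anhydrides with organozinc reagents to keto acids; new here is a glutaric anhydride whose only substituent is a 3-silyloxy group two bonds away from each carbonyl. No ring is closed; the anhydride ring is opened. The C5 stereocentre is created by the choice between the two carbonyl groups and not by a bond at C5, and that choice is under catalyst control: the ligand pocket must read the bulky silyloxy group, which biases the half-chair of 5, so that insertion takes place at the carbonyl whose conversion into the ketone gives (S)-6. Single addition is secured because the second carbonyl is released as an unreactive carboxylate and the new ketone does not react with an alkylzinc halide. Reductive elimination must outrun β-hydride elimination from the arylethyl–rhodium intermediate, which the chelating P,N ligand and a low stationary concentration of 4 should favour. The silyloxy group is kept because no enolate is formed at any stage.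

Step 5
Reactants: 6 (3S)-7-[4-(benzyloxy)-3-methoxyphenyl]-3-[(tert-butyldimethylsilyl)oxy]-5-oxoheptanoic acid
Product: 7 S-ethyl (3S)-7-[4-(benzyloxy)-3-methoxyphenyl]-3-[(tert-butyldimethylsilyl)oxy]-5-oxoheptanethioate
Conditions: EtSH, EDC·HCl, DMAP (cat.), CH2Cl2, 0 °C to rt
Reagents that add atoms: ethanethiol, CCS
Why: Steglich-type thioesterification through the O-acylisourea and acylpyridinium; the thiol is a soft, fast nucleophile, so neither the ketone nor the silyl ether is involved and C5 is untouched.

Step 6
Reactants: 7 S-ethyl (3S)-7-[4-(benzyloxy)-3-methoxyphenyl]-3-[(tert-butyldimethylsilyl)oxy]-5-oxoheptanethioate; 8 4-bromo-1,2-bis(benzyloxy)benzene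
Product: 11 (3S)-7-[4-(benzyloxy)-3-methoxyphenyl]-1-[3,4-bis(benzyloxy)phenyl]-3-[(tert-butyldimethylsilyl)oxy]heptane-1,5-dione, via aryllithium 9 (not isolated), via arylzinc chloride 10 (not isolated)
Conditions: 8, n-BuLi (not in excess), THF, −78 °C; ZnCl2, −78 °C to rt; then 7, PdCl2(PPh3)2 (cat.), THF–toluene, rt
Reagents that add atoms: none
Why: Fukuyama coupling: palladium(0) inserts into the acyl–sulfur bond of 7, the arylzinc chloride transmetalates and reductive elimination gives the aryl ketone. An arylzinc halide does not add to the C3 ketone and the medium is neutral, so the β-silyloxy group and C5 are not affected; the aryllithium is fully converted into the zinc reagent before 7 is added.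

Step 7
Reactants: 11 (3S)-7-[4-(benzyloxy)-3-methoxyphenyl]-1-[3,4-bis(benzyloxy)phenyl]-3-[(tert-butyldimethylsilyl)oxy]heptane-1,5-dione
Product: 12 (5R)-5-[(tert-butyldimethylsilyl)oxy]-7-(3,4-dihydroxyphenyl)-1-(4-hydroxy-3-methoxyphenyl)heptan-3-one
Conditions: H2 (1–4 bar), 10% Pd/C, EtOAc–AcOH, rt to 40 °C
Reagents that add atoms: none
Why: Catalytic hydrogenolysis: an aryl ketone on an oxygen-rich ring is reduced on palladium through the benzylic carbinol to the methylene group, and the three O-benzyl ethers are cleaved under the same conditions, while a dialkyl ketone and a silyl ether are not substrates in a weakly acidic, non-alcoholic medium. No bond at C5 is made or broken, so the configuration is kept; the descriptor changes from S to R only because C7 loses its oxygen.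

Step 8
Reactants: 12 (5R)-5-[(tert-butyldimethylsilyl)oxy]-7-(3,4-dihydroxyphenyl)-1-(4-hydroxy-3-methoxyphenyl)heptan-3-one
Product: 13 (5R)-7-(3,4-dihydroxyphenyl)-5-hydroxy-1-(4-hydroxy-3-methoxyphenyl)heptan-3-one
Conditions: 48% aq. HF, MeCN, 0 °C to rt, under argon
Reagents that add atoms: none
Why: Fluoride-driven cleavage of the O–Si bond under mildly acidic conditions, the usual way to free a β-hydroxy ketone without retro-aldol or E1cB loss of the oxygen; the catechol is not deprotonated and so is not oxidised, and the C5–O bond is not broken, so the configuration is retained.

## Compound list

1 | homovanillyl alcohol [4-(2-hydroxyethyl)-2-methoxyphenol] | COc1cc(CCO)ccc1O | starting material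
2 | 2-[4-(benzyloxy)-3-methoxyphenyl]ethan-1-ol | COc1cc(CCO)ccc1OCc1ccccc1 | intermediate
3 | 1-(benzyloxy)-4-(2-iodoethyl)-2-methoxybenzene | COc1cc(CCI)ccc1OCc1ccccc1 | intermediate
4 | {2-[4-(benzyloxy)-3-methoxyphenyl]ethyl}zinc iodide | COc1cc(CC[Zn]I)ccc1OCc1ccccc1 | intermediate
5 | 3-[(tert-butyldimethylsilyl)oxy]glutaric anhydride | O=C1CC(O[Si](C)(C)C(C)(C)C)CC(=O)O1 | starting material
6 | (3S)-7-[4-(benzyloxy)-3-methoxyphenyl]-3-[(tert-butyldimethylsilyl)oxy]-5-oxoheptanoic acid | COc1cc(CCC(=O)C[C@H](O[Si](C)(C)C(C)(C)C)CC(=O)O)ccc1OCc1ccccc1 | intermediate
7 | S-ethyl (3S)-7-[4-(benzyloxy)-3-methoxyphenyl]-3-[(tert-butyldimethylsilyl)oxy]-5-oxoheptanethioate | COc1cc(CCC(=O)C[C@H](O[Si](C)(C)C(C)(C)C)CC(=O)SCC)ccc1OCc1ccccc1 | intermediate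
8 | 4-bromo-1,2-bis(benzyloxy)benzene | Brc1ccc(OCc2ccccc2)c(OCc2ccccc2)c1 | starting material
9 | [3,4-bis(benzyloxy)phenyl]lithium | [Li]c1ccc(OCc2ccccc2)c(OCc2ccccc2)c1 | intermediate
10 | [3,4-bis(benzyloxy)phenyl]zinc chloride | Cl[Zn]c1ccc(OCc2ccccc2)c(OCc2ccccc2)c1 | intermediate
11 | (3S)-7-[4-(benzyloxy)-3-methoxyphenyl]-1-[3,4-bis(benzyloxy)phenyl]-3-[(tert-butyldimethylsilyl)oxy]heptane-1,5-dione | COc1cc(CCC(=O)C[C@H](O[Si](C)(C)C(C)(C)C)CC(=O)c2ccc(OCc3ccccc3)c(OCc3ccccc3)c2)ccc1OCc1ccccc1 | intermediate
12 | (5R)-5-[(tert-butyldimethylsilyl)oxy]-7-(3,4-dihydroxyphenyl)-1-(4-hydroxy-3-methoxyphenyl)heptan-3-one | COc1cc(CCC(=O)C[C@H](O[Si](C)(C)C(C)(C)C)CCc2ccc(O)c(O)c2)ccc1O | intermediate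
13 | (5R)-7-(3,4-dihydroxyphenyl)-5-hydroxy-1-(4-hydroxy-3-methoxyphenyl)heptan-3-one | COc1cc(CCC(=O)C[C@H](O)CCc2ccc(O)c(O)c2)ccc1O | target

## Step count and least certain steps

Total step count: 8. Longest linear sequence: 8 steps (1 to 13; 5 and 8 are bought and enter directly).

Step 4 (key step, proposed new method). The most likely failure is poor discrimination between the two enantiotopic carbonyl groups, because the only substituent the ligand can read sits two bonds from each carbonyl and not next to it as in the known meso anhydrides. The second risk is β-hydride elimination from the arylethyl–rhodium intermediate, which would divert the nucleophile to the styrene and the reduced arene. The third is decarbonylation of the acyl–rhodium species followed by loss of the silyloxy group. The fallback uses known chemistry and sets out from 5. Organocatalytic enantioselective thiolysis of the anhydride with benzyl mercaptan and a bifunctional cinchona-alkaloid sulfonamide (the pseudo-enantiomer that opens the carbonyl destined to become C3) should give (3R)-5-(benzylsulfanyl)-3-[(tert-butyldimethylsilyl)oxy]-5-oxopentanoic acid F1. Fukuyama coupling of the thioester end of F1 with about two equivalents of 4 (the first is spent on the acidic proton; PdCl2(PPh3)2 cat., THF–toluene, rt, acidic work-up) then comes back to the route at 6. The stereocentre is set there by an established anhydride desymmetrisation, and the C2–C3 bond by an established acyl coupling.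

Step 7. The most likely failure is stalling of the deoxygenation. Once the benzyl groups are gone, the ketone is a 4-hydroxyaryl ketone of low electrophilicity, so reduction may stop at the ketone or the benzylic carbinol. The carbinol can also close onto the C3 ketone as a six-membered lactol and be diverted to a cyclic ether. More acid would help the C–O hydrogenolysis but risks loss of the C5 oxygen by elimination; loss of the silyl group alone would be harmless, since it only anticipates step 8. The fallback sets out from 11 and separates carbonyl reduction from C–O hydrogenolysis. A ruthenium–arene–TsDPEN transfer-hydrogenation catalyst with formic acid and triethylamine reduces aryl ketones but not simple dialkyl ketones, and should give (5R)-1-[4-(benzyloxy)-3-methoxyphenyl]-7-[3,4-bis(benzyloxy)phenyl]-5-[(tert-butyldimethylsilyl)oxy]-7-hydroxyheptan-3-one F2 as a mixture of C7 epimers while the phenols are still benzylated. Hydrogenolysis of the electron-rich benzylic carbinol and of the benzyl ethers (H2, Pd/C, EtOAc–EtOH) then comes back to the route at 12.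

Step 6. The most likely failures are decarbonylation of the acyl–palladium intermediate followed by β-elimination of the silyloxy group, slow transmetalation or homocoupling of the electron-rich arylzinc, and transfer of a butyl group if any butylzinc species is carried over from the halogen–lithium exchange. The fallback sets out from 7 and changes the nucleophile and the activation mode. A Liebeskind–Srogl coupling with commercial [3,4-bis(benzyloxy)phenyl]boronic acid F3 (Pd2(dba)3 and tri(2-furyl)phosphine cat., copper(I) thiophene-2-carboxylate, THF, 50 °C) is base-free, uses no organolithium or zinc reagent, and comes back to the route at 11.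

## Further compounds

F1 | step 4 | (3R)-5-(benzylsulfanyl)-3-[(tert-butyldimethylsilyl)oxy]-5-oxopentanoic acid | O=C(SCc1ccccc1)C[C@H](O[Si](C)(C)C(C)(C)C)CC(=O)O
F2 | step 7 | (5R)-1-[4-(benzyloxy)-3-methoxyphenyl]-7-[3,4-bis(benzyloxy)phenyl]-5-[(tert-butyldimethylsilyl)oxy]-7-hydroxyheptan-3-one (mixture of C7 epimers) | COc1cc(CCC(=O)C[C@H](O[Si](C)(C)C(C)(C)C)CC(O)c2ccc(OCc3ccccc3)c(OCc3ccccc3)c2)ccc1OCc1ccccc1
F3 | step 6 | [3,4-bis(benzyloxy)phenyl]boronic acid | OB(O)c1ccc(OCc2ccccc2)c(OCc2ccccc2)c1
A1 | alternative 1 | (E)-7-[3,4-bis(benzyloxy)phenyl]-1-(4-hydroxy-3-methoxyphenyl)hept-1-ene-3,5-dione | COc1cc(/C=C/C(=O)CC(=O)CCc2ccc(OCc3ccccc3)c(OCc3ccccc3)c2)ccc1O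
A2 | alternative 1 | (R,E)-7-[3,4-bis(benzyloxy)phenyl]-5-hydroxy-1-(4-hydroxy-3-methoxyphenyl)hept-1-en-3-one | COc1cc(/C=C/C(=O)C[C@H](O)CCc2ccc(OCc3ccccc3)c(OCc3ccccc3)c2)ccc1O
A3 | alternative 2 | (R)-2-{2-[3,4-bis(benzyloxy)phenyl]ethyl}oxirane | C1[C@H](O1)CCc1ccc(OCc2ccccc2)c(OCc2ccccc2)c1
A4 | alternative 2 | 2-{2-[4-(benzyloxy)-3-methoxyphenyl]ethyl}-1,3-dithiane | COc1cc(CCC2SCCCS2)ccc1OCc1ccccc1
A5 | alternative 2 | (2-{2-[4-(benzyloxy)-3-methoxyphenyl]ethyl}-1,3-dithian-2-yl)lithium | COc1cc(CCC2([Li])SCCCS2)ccc1OCc1ccccc1
A6 | alternative 2 | (R)-4-[3,4-bis(benzyloxy)phenyl]-1-(2-{2-[4-(benzyloxy)-3-methoxyphenyl]ethyl}-1,3-dithian-2-yl)butan-2-ol | COc1cc(CCC2(C[C@H](O)CCc3ccc(OCc4ccccc4)c(OCc4ccccc4)c3)SCCCS2)ccc1OCc1ccccc1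
A7 | alternative 3 | 2-[4-(benzyloxy)-3-methoxyphenyl]-4H-pyran-4-one | COc1cc(-c2cc(=O)cco2)ccc1OCc1ccccc1
A8 | alternative 3 | {2-[3,4-bis(benzyloxy)phenyl]ethyl}magnesium bromide | Br[Mg]CCc1ccc(OCc2ccccc2)c(OCc2ccccc2)c1
A9 | alternative 3 | (R)-2-{2-[3,4-bis(benzyloxy)phenyl]ethyl}-6-[4-(benzyloxy)-3-methoxyphenyl]-2,3-dihydro-4H-pyran-4-one | O=C1C[C@H](OC(c2ccc(OCc3ccccc3)c(OC)c2)=C1)CCc1ccc(OCc2ccccc2)c(OCc2ccccc2)c1
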